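**Plan**

1. Retrosynthesis first cuts the two interflavan bonds, C4 of each fisetinidol unit to C8 and to C6 of ring A of the central catechin. Each fisetinidol unit is then cut at O1–C8a and C4a–C4, so that its ring A leaves as an aryne and its ring C opens to an O–C2–C3–C4 chain (an anti α-benzyloxy-β-hydroxy thioester).
2. Enabling feature: in ring C, O1 and C4 sit on the adjacent ring-A carbons C8a and C4a. In the open chain O1 is a free hydroxyl oxygen on C2 and C4 can be held at the acyl level. The 5-deoxy ring A has a free C5 next to C4a, which can carry a temporary chlorine that steers the aryne addition.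
3. Forward order: ring B and the chain are joined by an anti-selective Mukaiyama glycolate aldol. Rings A and C of the fisetinidol unit then arise in one aryne annulation (a protected dihydroflavonol), and the C4 ketone is reduced to the carbinol.
4. Two equivalents of this one building block alkylate tetra-O-benzylcatechin at C8 and C6. The two flanking units are identical, so the order of attack is immaterial. One hydrogenolysis removes twelve benzyl groups and both chlorines.
5. Stereochemistry: C2 and C3 of both fisetinidol units come from the enantioselective anti aldol, and C2 and C3 of the central unit from (+)-catechin. Both C4 centres are set by attack on the flavan-4-yl cation trans to the C3 benzyloxy group (4α).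

Key step: step 7

Assumption: the L-proline-derived diamine is taken to give the (2R,3R) anti aldol 13; should it give the antipode, the D-proline-derived diamine is used with no other change.

**Route**

Step 1
Reactants: 1 4-(benzyloxy)phenol
Product: 2 4-(benzyloxy)-2-chlorophenol
Conditions: SO2Cl2 (1.05 equiv), i-Bu2NH (5 mol%), toluene, 0 °C to rt
Reagents that add atoms: sulfuryl chloride, O=S(=O)(Cl)Cl
Why: Electrophilic aromatic chlorination; the free hydroxyl is the stronger director and its para position is blocked, so chlorine should enter ortho to OH (amine-catalysed ortho-chlorination of phenols).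

Step 2
Reactants: 2 4-(benzyloxy)-2-chlorophenol
Product: 3 4-(benzyloxy)-2-bromo-6-chlorophenol
Conditions: NBS (1.0 equiv), i-Pr2NH (10 mol%), CH2Cl2, 0 °C
Reagents that add atoms: N-bromosuccinimide, O=C1CCC(=O)N1Br
Why: Electrophilic aromatic bromination at the one remaining position ortho to the hydroxyl group.

Step 3
Reactants: 3 4-(benzyloxy)-2-bromo-6-chlorophenol
Product: 6 4-(benzyloxy)-2-chloro-6-(trimethylsilyl)phenyl trifluoromethanesulfonate, via aryl trimethylsilyl ether 4 (not isolated), via lithium 2-silylphenolate 5 (not isolated)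
Conditions: hexamethyldisilazane, THF, 65 °C, then evaporation; n-BuLi, THF, −78 °C; Tf2O, −78 °C to rt
Reagents that add atoms: hexamethyldisilazane, C[Si](C)(C)N[Si](C)(C)C; trifluoromethanesulfonic anhydride, O=S(=O)(OS(=O)(=O)C(F)(F)F)C(F)(F)F
Why: O-silylation, bromine–lithium exchange (bromine exchanges, chlorine does not) followed by 1,3 O-to-C silyl migration (retro-Brook rearrangement) and O-triflation of the phenolate, the standard route to 2-(trimethylsilyl)aryl triflate aryne precursors.

Step 4
Reactants: 7 (benzyloxy)acetyl chloride; 8 ethanethiol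
Product: 9 S-ethyl 2-(benzyloxy)ethanethioate
Conditions: pyridine, CH2Cl2, 0 °C to rt
Reagents that add atoms: none
Why: Nucleophilic acyl substitution of the acid chloride by the thiol (thioesterification).

Step 5
Reactants: 9 S-ethyl 2-(benzyloxy)ethanethioate
Product: 10 (Z)-{[2-(benzyloxy)-1-(ethylsulfanyl)ethenyl]oxy}trimethylsilane
Conditions: LDA, THF, −78 °C; then Me3SiCl, −78 °C to rt; distillation
Reagents that add atoms: chlorotrimethylsilane, C[Si](C)(C)Cl
Why: Kinetic enolisation of the thioester and O-silylation should give the ketene silyl acetal, the (Z) isomer being the one expected for alkylthio esters under these conditions.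

Step 6
Reactants: 10 (Z)-{[2-(benzyloxy)-1-(ethylsulfanyl)ethenyl]oxy}trimethylsilane; 11 3,4-bis(benzyloxy)benzaldehyde
Product: 13 S-ethyl (2R,3R)-2-(benzyloxy)-3-[3,4-bis(benzyloxy)phenyl]-3-hydroxypropanethioate, via aldol trimethylsilyl ether 12 (not isolated)
Conditions: Sn(OTf)2 (20 mol%), (S)-1-methyl-2-[(naphthalen-1-ylamino)methyl]pyrrolidine (22 mol%), EtCN, −78 °C, slow addition of 10 and 11; then citric acid, MeOH, rt
Reagents that add atoms: none
Why: Catalytic asymmetric Mukaiyama aldol: the chiral divalent-tin triflate–diamine Lewis acid exposes one face of the aldehyde, and the α-benzyloxy ketene silyl acetal reacts through an open transition state with the benzyloxy oxygen on tin, which should give the anti (2R,3R) adduct and so sets C2 and C3 of ring C; mild acid then removes the silyl group.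

Step 7
Reactants: 13 S-ethyl (2R,3R)-2-(benzyloxy)-3-[3,4-bis(benzyloxy)phenyl]-3-hydroxypropanethioate; 6 4-(benzyloxy)-2-chloro-6-(trimethylsilyl)phenyl trifluoromethanesulfonate
Product: 16 (2R,3R)-3,7-bis(benzyloxy)-2-[3,4-bis(benzyloxy)phenyl]-5-chloro-2,3-dihydro-4H-chromen-4-one, via 3-(benzyloxy)-5-chlorobenzyne 14 (not isolated), via ortho-aryloxy aryl anion 15 (not isolated)
Conditions: KF, 18-crown-6, THF, −20 °C to rt, slow addition of 6 (2.2 equiv)
Reagents that add atoms: none
Why: Proposed new method: fluoride desilylates 6 to aryne 14, the hydroxyl oxygen of 13 adds to the aryne carbon remote from chlorine (the future C8a), and the ortho aryl anion 15 so formed attacks the thioester carbonyl (the future C4) and expels ethanethiolate, so that O1–C8a and C4a–C4 are made in one formal [4+2] annulation. The closest known reaction type is the aryne annulation of salicylate esters to xanthones and of N–H anthranilate esters to acridones (heteroatom addition to an aryne, then intramolecular acyl capture by the aryl anion); what is new is an aliphatic aldol hydroxyl as the nucleophile. Ring C closes in the C–C bond-forming event by 6-exo-trig attack of the aryl anion on the acyl carbon. No stereocentre is formed: C2 and C3 come unchanged from 13, and the anti relationship of the chain becomes the 2,3-trans arrangement of the ring. Regioselectivity is secured by the C5 chlorine, which distorts the aryne so that the remote carbon is the more electrophilic one and stabilises the developing negative charge at the adjacent C4a inductively (the known behaviour of 3-haloarynes). The step further needs acyl capture to outrun protonation of the aryl anion (aprotic medium, reactive thioester, six-membered transition state) and needs the aldol to survive (low temperature, no stoichiometric alkoxide, so retro-aldol and C3 epimerisation are held back); the excess of 6 consumes the released thiolate.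

Step 8
Reactants: 16 (2R,3R)-3,7-bis(benzyloxy)-2-[3,4-bis(benzyloxy)phenyl]-5-chloro-2,3-dihydro-4H-chromen-4-one
Product: 17 (2R,3S,4R)-3,7-bis(benzyloxy)-2-[3,4-bis(benzyloxy)phenyl]-5-chloro-3,4-dihydro-2H-chromen-4-ol
Conditions: NaBH4, THF–MeOH, 0 °C
Reagents that add atoms: none
Why: Hydride 1,2-reduction of the aryl ketone; axial delivery should give mainly the equatorial 3,4-trans carbinol (4R), and the C4 epimer would serve equally because C4 is ionised in step 10.

Step 9
Reactants: 18 (+)-catechin
Product: 19 (2R,3S)-5,7-bis(benzyloxy)-2-[3,4-bis(benzyloxy)phenyl]-3,4-dihydro-2H-chromen-3-ol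
Conditions: BnBr (4.4 equiv), K2CO3, DMF, rt
Reagents that add atoms: benzyl bromide, BrCc1ccccc1
Why: Williamson etherification; carbonate deprotonates only the four phenols, so the secondary C3 hydroxyl should stay free and C2 and C3 are untouched.

Step 10
Reactants: 17 (2R,3S,4R)-3,7-bis(benzyloxy)-2-[3,4-bis(benzyloxy)phenyl]-5-chloro-3,4-dihydro-2H-chromen-4-ol; 19 (2R,3S)-5,7-bis(benzyloxy)-2-[3,4-bis(benzyloxy)phenyl]-3,4-dihydro-2H-chromen-3-ol
Product: 20 (2R,3S)-5,7-bis(benzyloxy)-2-[3,4-bis(benzyloxy)phenyl]-6,8-bis{(2R,3S,4α)-3,7-bis(benzyloxy)-2-[3,4-bis(benzyloxy)phenyl]-5-chloro-3,4-dihydro-2H-chromen-4-yl}-3,4-dihydro-2H-chromen-3-ol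
Conditions: 17 (2.4 equiv), BF3·OEt2 (30 mol%), 4 Å molecular sieves, CH2Cl2, −40 to 0 °C
Reagents that add atoms: none
Why: Friedel–Crafts alkylation: Lewis-acid ionisation of the C4 carbinol gives a benzylic cation stabilised by O1 and the para C7 benzyloxy group, and the phloroglucinol-type ring A of 19 should attack it at C8 and then at C6, each time on the face opposite the pseudo-equatorial C3 benzyloxy group, which sets both new C4 centres 3,4-trans (4α); the chlorinated ring A of 17 is too poor a nucleophile to self-condense.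

Step 11
Reactants: 20 the dodeca-O-benzyl dichloro triflavanoid of step 10
Product: 21 fisetinidol-(4α→8)-catechin-(6→4α)-fisetinidol, (2R,3S)-2-(3,4-dihydroxyphenyl)-6,8-bis[(2R,3S,4S)-2-(3,4-dihydroxyphenyl)-3,7-dihydroxy-3,4-dihydro-2H-chromen-4-yl]-3,4-dihydro-2H-chromene-3,5,7-triol
Conditions: H2 (1 atm), Pd(OH)2/C, NaOAc, THF–MeOH–H2O, rt
Reagents that add atoms: none
Why: Heterogeneous hydrogenolysis should cleave the twelve benzyl ethers and, with acetate as acceptor for HCl, both aryl C–Cl bonds (hydrodechlorination), while the ring-C ethers, the interflavan bonds and all stereocentres stay untouched.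

**Compound list**

1 | 4-(benzyloxy)phenol | Oc1ccc(OCc2ccccc2)cc1 | starting material
2 | 4-(benzyloxy)-2-chlorophenol | Oc1ccc(OCc2ccccc2)cc1Cl | intermediate
3 | 4-(benzyloxy)-2-bromo-6-chlorophenol | Oc1c(Cl)cc(OCc2ccccc2)cc1Br | intermediate
4 | [4-(benzyloxy)-2-bromo-6-chlorophenoxy]trimethylsilane | C[Si](C)(C)Oc1c(Cl)cc(OCc2ccccc2)cc1Br | intermediate
5 | lithium 4-(benzyloxy)-2-chloro-6-(trimethylsilyl)phenolate | [Li+].[O-]c1c(Cl)cc(OCc2ccccc2)cc1[Si](C)(C)C | intermediate
6 | 4-(benzyloxy)-2-chloro-6-(trimethylsilyl)phenyl trifluoromethanesulfonate | C[Si](C)(C)c1cc(OCc2ccccc2)cc(Cl)c1OS(=O)(=O)C(F)(F)F | intermediate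
7 | (benzyloxy)acetyl chloride | O=C(Cl)COCc1ccccc1 | starting material
8 | ethanethiol | CCS | starting material
9 | S-ethyl 2-(benzyloxy)ethanethioate | CCSC(=O)COCc1ccccc1 | intermediate
10 | (Z)-{[2-(benzyloxy)-1-(ethylsulfanyl)ethenyl]oxy}trimethylsilane | CCS/C(O[Si](C)(C)C)=C\OCc1ccccc1 | intermediate
11 | 3,4-bis(benzyloxy)benzaldehyde | O=Cc1ccc(OCc2ccccc2)c(OCc2ccccc2)c1 | starting material
12 | S-ethyl (2R,3R)-2-(benzyloxy)-3-[3,4-bis(benzyloxy)phenyl]-3-[(trimethylsilyl)oxy]propanethioate | C[Si](C)(C)O[C@H](c1ccc(OCc2ccccc2)c(OCc2ccccc2)c1)[C@@H](OCc1ccccc1)C(=O)SCC | intermediate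
13 | S-ethyl (2R,3R)-2-(benzyloxy)-3-[3,4-bis(benzyloxy)phenyl]-3-hydroxypropanethioate | O[C@H](c1ccc(OCc2ccccc2)c(OCc2ccccc2)c1)[C@@H](OCc1ccccc1)C(=O)SCC | intermediate
14 | 3-(benzyloxy)-5-chlorobenzyne | ClC1=CC(OCc2ccccc2)=CC#C1 | intermediate
15 | S-ethyl (2R,3R)-2-(benzyloxy)-3-[3,4-bis(benzyloxy)phenyl]-3-[5-(benzyloxy)-3-chloro-2-potassiophenoxy]propanethioate (aryl anion, potassium counter-ion) | Clc1cc(OCc2ccccc2)cc(O[C@H](c2ccc(OCc3ccccc3)c(OCc3ccccc3)c2)[C@@H](OCc2ccccc2)C(=O)SCC)[c-]1.[K+] | intermediate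
16 | (2R,3R)-3,7-bis(benzyloxy)-2-[3,4-bis(benzyloxy)phenyl]-5-chloro-2,3-dihydro-4H-chromen-4-one | c1ccccc1COc1cc(Cl)c2c(c1)O[C@H](c1ccc(OCc3ccccc3)c(OCc3ccccc3)c1)[C@@H](OCc1ccccc1)C2=O | intermediate
17 | (2R,3S,4R)-3,7-bis(benzyloxy)-2-[3,4-bis(benzyloxy)phenyl]-5-chloro-3,4-dihydro-2H-chromen-4-ol | c1ccccc1COc1cc(Cl)c2c(c1)O[C@H](c1ccc(OCc3ccccc3)c(OCc3ccccc3)c1)[C@@H](OCc1ccccc1)[C@@H]2O | intermediate
18 | (+)-catechin, (2R,3S)-2-(3,4-dihydroxyphenyl)-3,4-dihydro-2H-chromene-3,5,7-triol | Oc1cc(O)c2c(c1)O[C@H](c1ccc(O)c(O)c1)[C@@H](O)C2 | starting material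
19 | (2R,3S)-5,7-bis(benzyloxy)-2-[3,4-bis(benzyloxy)phenyl]-3,4-dihydro-2H-chromen-3-ol | c1ccccc1COc1cc(OCc2ccccc2)c2c(c1)O[C@H](c1ccc(OCc3ccccc3)c(OCc3ccccc3)c1)[C@@H](O)C2 | intermediate
20 | dodeca-O-benzyl ether of the target with chlorine at C5 of both fisetinidol units; both C4–aryl bonds trans to the adjacent C3 benzyloxy group (4α); central C3 hydroxyl free | c1ccccc1COc1cc(Cl)c2c(c1)O[C@H](c1ccc(OCc3ccccc3)c(OCc3ccccc3)c1)[C@@H](OCc1ccccc1)[C@@H]2c1c(OCc3ccccc3)c2c(c([C@@H]3c4c(Cl)cc(OCc5ccccc5)cc4O[C@H](c4ccc(OCc5ccccc5)c(OCc5ccccc5)c4)[C@H]3OCc3ccccc3)c1OCc1ccccc1)O[C@H](c1ccc(OCc3ccccc3)c(OCc3ccccc3)c1)[C@@H](O)C2 | intermediate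
21 | fisetinidol-(4α→8)-catechin-(6→4α)-fisetinidol | Oc1ccc2c(c1)O[C@H](c1ccc(O)c(O)c1)[C@@H](O)[C@@H]2c1c(O)c2c(c([C@@H]3c4ccc(O)cc4O[C@H](c4ccc(O)c(O)c4)[C@H]3O)c1O)O[C@H](c1ccc(O)c(O)c1)[C@@H](O)C2 | target

**Step count and risks**

Total step count: 11. Longest linear sequence: 7 steps (steps 1, 2, 3, 7, 8, 10, 11; the branch through steps 4, 5, 6 is equally long).

Steps most likely to fail:

Step 7. The aryl anion may be protonated before it reaches the thioester, which gives simple O-arylation. The aldol may fragment by retro-aldol or epimerise at C3 under fluoride. The ortho-chloro aryl anion may lose chloride, and THF may be drawn into the aryne addition. Fallback, by known chemistry, from 13 and 6 back to 16: the two bonds are made one after the other. With CsF in MeCN at rt, 13 and 6 should undergo O–H insertion of the alcohol into the aryne, the medium protonating the aryl anion, to give S-ethyl (2R,3R)-2-(benzyloxy)-3-[3,4-bis(benzyloxy)phenyl]-3-[3-(benzyloxy)-5-chlorophenoxy]propanethioate F1. Silver-assisted hydrolysis (AgOCOCF3, THF–H2O) would give (2R,3R)-2-(benzyloxy)-3-[3,4-bis(benzyloxy)phenyl]-3-[3-(benzyloxy)-5-chlorophenoxy]propanoic acid F2. Trifluoroacetic anhydride in CH2Cl2 at 0 °C should then close ring C by intramolecular Friedel–Crafts acylation, expected para to the benzyloxy group, which returns to 16.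

Step 10. The second alkylation, at the position flanked by two benzyloxy groups, may stall. Facial selectivity at C4 may be poor, and the Lewis acid may reopen interflavan bonds already formed. Fallback, from 16 and 18 to 21: the coupling is moved to the free phenols. Hydrogenolysis of 16 (H2, Pd(OH)2/C, NaOAc, EtOAc–MeOH) should remove the four benzyl groups and the chlorine to give (2R,3R)-3,7,3',4'-tetrahydroxyflavanone, (+)-fustin F3. NaBH4 in EtOH would give the (2R,3S,4R)-flavan-3,4-diol, (+)-mollisacacidin F4. Acid-catalysed condensation of F4 (2.2 equiv) with (+)-catechin 18 in 0.1 M aqueous HCl at rt, a known reaction type in which the C4 cation is attacked trans to the C3 hydroxyl at C8 and C6 of catechin, should give 21 directly after chromatography.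

Step 11. Hydrodechlorination of the two hindered aryl chlorides may stay incomplete while debenzylation proceeds, and forcing the reaction may cleave the benzylic C2–O1 bonds. Fallback, from 17 to 21: the chlorine is taken out right after it has done its work. Homogeneous palladium-catalysed transfer hydrodechlorination of 17 (Pd(OAc)2, P(t-Bu)3·HBF4, HCO2Na, DMF, 80 °C), which leaves benzyl ethers alone, would give (2R,3S,4R)-3,7-bis(benzyloxy)-2-[3,4-bis(benzyloxy)phenyl]-3,4-dihydro-2H-chromen-4-ol F5. Coupling of F5 with 19 under the conditions of step 10 would give the chlorine-free dodeca-O-benzyl triflavanoid F6. Plain hydrogenolysis (H2, Pd(OH)2/C, THF–MeOH) would then give 21.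

**Further compounds**

F1 | step 7 | S-ethyl (2R,3R)-2-(benzyloxy)-3-[3,4-bis(benzyloxy)phenyl]-3-[3-(benzyloxy)-5-chlorophenoxy]propanethioate | Clc1cc(OCc2ccccc2)cc(O[C@H](c2ccc(OCc3ccccc3)c(OCc3ccccc3)c2)[C@@H](OCc2ccccc2)C(=O)SCC)c1
F2 | step 7 | (2R,3R)-2-(benzyloxy)-3-[3,4-bis(benzyloxy)phenyl]-3-[3-(benzyloxy)-5-chlorophenoxy]propanoic acid | Clc1cc(OCc2ccccc2)cc(O[C@H](c2ccc(OCc3ccccc3)c(OCc3ccccc3)c2)[C@@H](OCc2ccccc2)C(O)=O)c1
F3 | step 10 | (+)-fustin, (2R,3R)-2-(3,4-dihydroxyphenyl)-3,7-dihydroxy-2,3-dihydro-4H-chromen-4-one | Oc1ccc2c(c1)O[C@H](c1ccc(O)c(O)c1)[C@@H](O)C2=O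
F4 | step 10 | (+)-mollisacacidin, (2R,3S,4R)-2-(3,4-dihydroxyphenyl)-3,4-dihydro-2H-chromene-3,4,7-triol | Oc1ccc2c(c1)O[C@H](c1ccc(O)c(O)c1)[C@@H](O)[C@@H]2O
F5 | step 11 | (2R,3S,4R)-3,7-bis(benzyloxy)-2-[3,4-bis(benzyloxy)phenyl]-3,4-dihydro-2H-chromen-4-ol | c1ccccc1COc1ccc2c(c1)O[C@H](c1ccc(OCc3ccccc3)c(OCc3ccccc3)c1)[C@@H](OCc1ccccc1)[C@@H]2O
F6 | step 11 | chlorine-free dodeca-O-benzyl ether of the target (analogue of 20 without chlorine) | c1ccccc1COc1ccc2c(c1)O[C@H](c1ccc(OCc3ccccc3)c(OCc3ccccc3)c1)[C@@H](OCc1ccccc1)[C@@H]2c1c(OCc3ccccc3)c2c(c([C@@H]3c4ccc(OCc5ccccc5)cc4O[C@H](c4ccc(OCc5ccccc5)c(OCc5ccccc5)c4)[C@H]3OCc3ccccc3)c1OCc1ccccc1)O[C@H](c1ccc(OCc3ccccc3)c(OCc3ccccc3)c1)[C@@H](O)C2
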